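The question is what share of its E the larch flask has turned into G at 62 min, where E goes to G over the catalyst X; the two orders are asked beside it.

| setting | maple | oak | cedar | larch |
|---|---|---|---|---|
| E | 0.0500 M | 0.0500 M | 0.100 M | 0.0250 M |
| X | 0.00100 M | 0.00150 M | 0.00100 M | 0.00100 M |
| time |  |  |  | 62 min |

| run | time / min | [G] / M |
|---|---|---|
| maple run | 10 | 0.0053 |
| maple run | 21 | 0.0116 |
| maple run | 31 | 0.0174 |
| maple run | 41 | 0.0234 |
| maple run | 52 | 0.0294 |
| maple run | 62 | 0.0348 |
| oak run | 10 | 0.0080 |
| oak run | 21 | 0.0165 |
| oak run | 31 | 0.0244 |
| oak run | 41 | 0.0319 |
| oak run | 52 | 0.0395 |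
| oak run | 62 | 0.0435 |
| cedar run | 10 | 0.0061 |
| cedar run | 21 | 0.0141 |
| cedar run | 31 | 0.0251 |
| cedar run | 41 | 0.0344 |
| cedar run | 52 | 0.0468 |
| cedar run | 62 | 0.0583 |

(each reading ± 4 × 10⁻⁴ M)

- Overall: E -> G, with X as catalyst.
- Constant volume, constant temperature.
- What is held in complexes is read along with the free species.
- An order is taken over about fifteen percent of the charge, up and down.

- order of the initial rate in [X], near the charge of the maple run, the rate being that where two percent of its E are G
- order of the initial rate in [E], near the charge of the maple run, the rate being that where two percent of its E are G (one fixed amount of G, the same in the runs compared)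
- G in the larch run at 62 min, as a share of the E charged

Your hunch was that larch, holding half the E of maple, finishes in half the time. The readings point away from that scaling. The half-time, at which G reaches half the E charged, lies between neighbouring readings at 43.9 min in maple and at 54.8 min in cedar. So cedar, with twice the charge, takes longer than maple by a factor of 1.25. This reply assumes the same factor for the step down from maple, which gives larch a half-time of 35.2 min.

Larch at 62 min then stands at 1.76 half-times. This half-time count, a reduced time, is the time elapsed divided by the flask's own half-time, and the reply takes the share turned to follow it. Maple's last reading, at a count of 1.41, shows 69.6% of its charge as G. Oak, with a half-time of 31.8 min, shows 87.0% at a count of 1.95. A straight line between these two readings puts larch at 80.9%.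

The forecast gives orders of 0.9 in X and 0.25 in E and 80% for larch, remarking “Oak suggests slightly weaker activation”. The simulated flask gives orders of 0.97 in X and 0.38 in E, and 81.6% for larch, by this scheme:

    X + E ⇌ XE, settled at all times (49.10 L mol⁻¹)
    XE → G + X (1.452 min⁻¹)
    E + G → 2 G (1.194 L mol⁻¹ min⁻¹)
    2 E ⇌ E2, settled at all times (177.0 L mol⁻¹)

Larch holds 81.6% of its charge as G at a count of 1.76, a difference of 0.70 percentage points from the share reckoned above. Where G amounts to two percent of maple's E, cedar runs at 1.3 times the rate of maple. Maple reaches a quarter of its charge at 23.2 min and half at 44.4 min, so a quarter falls at a count of 0.521. That count on oak's half-time of 31.8 min gives 16.6 min, and oak reaches a quarter of its charge at 16.2 min.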